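Everything rests on cutting both ring bonds of C3, the unsubstituted CH of pyranone ring B that lies between the C4 carbonyl (attached to C4a of benzo ring A) and C2, which carries O1 and the pentadecyl chain. C3 is delivered by a silylated one-carbon phosphorus ylide, C4 is the carboxyl carbon of 2,6-dihydroxybenzoic acid, and O1–C2 plus the chain come from a phenolic hexadecanoate. In a single operation the ylide is acylated by a silyl ester (C3–C4) and the phosphorane so formed olefinates the ortho ester carbonyl (C2=C3), closing ring B. The precursor is symmetrical tert-butyldimethylsilyl 2,6-bis(hexadecanoyloxy)benzoate; its second ester becomes the protected C5 oxygen.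

Key step: step 4

Remark: atom labels follow chromone numbering (O1, C2, C3, C4, C4a, C5–C8, C8a); silyl ester 4 is assumed to be used as the crude, moisture-protected residue and ylide 9 as a filtered THF solution.

Step 1
Reactants: 1 2,6-dihydroxybenzoic acid; 2 hexadecanoyl chloride
Product: 3 2,6-bis(hexadecanoyloxy)benzoic acid
Conditions: 2 (2.3 equiv), pyridine, DMAP (cat.), CH2Cl2, 0 °C to rt; H2O quench, 1 M HCl wash, recrystallisation
Reagents that add atoms: none
Why: Pyridine/DMAP-promoted O-acylation of phenols by an acid chloride (nucleophile-catalysed esterification) should esterify both hydroxyls, since any mixed anhydride formed at the carboxyl group is itself a hexadecanoyl donor and reverts to the free acid in the aqueous quench, as in the usual preparation of O-acylsalicylic acids.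

Step 2
Reactants: 3 2,6-bis(hexadecanoyloxy)benzoic acid
Product: 4 tert-butyldimethylsilyl 2,6-bis(hexadecanoyloxy)benzoate
Conditions: TBSCl (1.1 equiv), Et3N (1.2 equiv), THF, 0 °C to rt; filtration under argon, evaporation
Reagents that add atoms: tert-butyldimethylsilyl chloride, CC(C)(C)[Si](C)(C)Cl
Why: Silyl ester formation by O-silylation of the triethylammonium carboxylate should be fast even for a 2,6-disubstituted benzoate because the reacting oxygen lies outside the crowded region, while the non-nucleophilic base and the water-free isolation keep the aryl esters and the hydrolytically labile silyl ester intact.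

Step 3
Reactants: 5 methyltriphenylphosphonium bromide; 6 chlorotrimethylsilane
Product: 9 (trimethylsilyl)methylenetriphenylphosphorane, via methylenetriphenylphosphorane 7 (not isolated), via (trimethylsilylmethyl)triphenylphosphonium chloride 8 (not isolated)
Conditions: 5 (2.0 equiv), NaN(SiMe3)2 (1.95 equiv), THF, 0 °C to rt; then 6 (1.0 equiv), 0 °C to rt; cannula filtration
Reagents that add atoms: none
Why: Deprotonation of the phosphonium salt gives the methylene ylide, C-silylation of half of it by Me3SiCl gives salt 8, and transylidation by the remaining ylide (8 being the stronger acid because silicon stabilises the adjacent carbanion) should give the silylated ylide, while the poorly soluble methyltriphenylphosphonium chloride and NaBr are removed by filtration.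

Step 4
Reactants: 4 tert-butyldimethylsilyl 2,6-bis(hexadecanoyloxy)benzoate; 9 (trimethylsilyl)methylenetriphenylphosphorane
Product: 11 4-oxo-2-pentadecyl-4H-chromen-5-yl hexadecanoate, via acylphosphorane 10 (not isolated)
Conditions: 9 (1.05 equiv) added slowly to 4, THF, 0 °C to rt; then reflux
Reagents that add atoms: none
Why: The nucleophilic ylide carbon of 9 adds to the silyl ester carbonyl of 4, the tetrahedral adduct expels tert-butyldimethylsilanolate, and this oxyanion strips the SiMe3 group from the α-silyl acylphosphonium ion as a disiloxane, so one equivalent of ylide should deliver the stabilised phosphorane 10 with the C3–C4 bond in place. On heating, the ylide carbon of 10 adds to the carbonyl carbon of an ortho hexadecanoate and the oxaphosphetane collapses with loss of Ph3PO, giving the C2=C3 bond while the ester oxygen stays as O1 and the pentadecyl chain sits on C2. The closest known reaction is the chromone synthesis from silyl esters of O-acylsalicylic acids and this same silylated ylide, that is, ylide acylation followed by intramolecular Wittig olefination of an ester carbonyl. Ring B closes as a six-membered ring by 6-exo-trig attack of C3 on the ester C=O, the only ring size available, and is driven by formation of the P=O bond and the conjugated γ-pyranone. No stereocentre is created and the endocyclic double bond has no geometric isomer. The selectivity needed is acylation at the silyl ester and not at the two aryl alkanoates; it is secured by the irreversible silanolate-to-silicon transfer that makes the silyl ester behave as an activated acyl donor, by the bulky tert-butyl group that blocks attack at silicon, and by adding barely one equivalent of ylide to the ester, while the symmetry of 4 means that whichever ortho ester is olefinated gives the same product and the other is left as the C5 ester.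

Step 5
Reactants: 11 4-oxo-2-pentadecyl-4H-chromen-5-yl hexadecanoate
Product: 12 5-hydroxy-2-pentadecyl-4H-chromen-4-one
Conditions: K2CO3 (0.2 equiv), MeOH/THF 1:1, 0 °C to rt; aq. NH4Cl
Reagents that add atoms: none
Why: Carbonate-catalysed transesterification with methanol should cleave the phenolic ester much faster than methoxide can add to C2 of the γ-pyranone, and the released 5-OH is held in a hydrogen bond to the C4 carbonyl, so ring B should survive at room temperature.

Compound list
1 | 2,6-dihydroxybenzoic acid | O=C(O)c1c(O)cccc1O | starting material
2 | hexadecanoyl chloride | CCCCCCCCCCCCCCCC(=O)Cl | starting material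
3 | 2,6-bis(hexadecanoyloxy)benzoic acid | CCCCCCCCCCCCCCCC(=O)Oc1cccc(OC(=O)CCCCCCCCCCCCCCC)c1C(=O)O | intermediate
4 | tert-butyldimethylsilyl 2,6-bis(hexadecanoyloxy)benzoate | CCCCCCCCCCCCCCCC(=O)Oc1cccc(OC(=O)CCCCCCCCCCCCCCC)c1C(=O)O[Si](C)(C)C(C)(C)C | intermediate
5 | methyltriphenylphosphonium bromide | C[P+](c1ccccc1)(c1ccccc1)c1ccccc1.[Br-] | starting material
6 | chlorotrimethylsilane | C[Si](C)(C)Cl | starting material
7 | methylenetriphenylphosphorane | C=P(c1ccccc1)(c1ccccc1)c1ccccc1 | intermediate (not isolated)
8 | (trimethylsilylmethyl)triphenylphosphonium chloride | C[Si](C)(C)C[P+](c1ccccc1)(c1ccccc1)c1ccccc1.[Cl-] | intermediate (not isolated)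
9 | (trimethylsilyl)methylenetriphenylphosphorane | C[Si](C)(C)C=P(c1ccccc1)(c1ccccc1)c1ccccc1 | intermediate
10 | [2-[2,6-bis(hexadecanoyloxy)phenyl]-2-oxoethylidene]triphenylphosphorane | CCCCCCCCCCCCCCCC(=O)Oc1cccc(OC(=O)CCCCCCCCCCCCCCC)c1C(=O)C=P(c1ccccc1)(c1ccccc1)c1ccccc1 | intermediate (not isolated)
11 | 4-oxo-2-pentadecyl-4H-chromen-5-yl hexadecanoate | CCCCCCCCCCCCCCCc1cc(=O)c2c(OC(=O)CCCCCCCCCCCCCCC)cccc2o1 | intermediate
12 | 5-hydroxy-2-pentadecyl-4H-chromen-4-one | CCCCCCCCCCCCCCCc1cc(=O)c2c(O)cccc2o1 | target

Total step count: 5. Longest linear sequence: 4 steps (steps 1, 2, 4 and 5); step 3 is a one-step branch that joins at step 4.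

Steps most likely to fail

Step 4. The silyl ester carbon is flanked by two ortho acyloxy groups, so the bulky ylide may be acylated instead by an unhindered aryl hexadecanoate, or phosphorane 10 may olefinate the ester carbonyl too slowly and allow acyl scrambling. The fallback gives up the ylide and makes the C2–C3 bond by Claisen-type C-acylation followed by cyclodehydration. It sets out from 2: purchased 2',6'-dihydroxyacetophenone F1 is deprotonated with LiN(SiMe3)2 (4 equiv) in THF at −78 °C and acylated on the enolate carbon with 2 (1 equiv). Acidic work-up should give 1-(2,6-dihydroxyphenyl)octadecane-1,3-dione F2. Warming F2 with catalytic H2SO4 in acetic acid should close ring B through either of the two equivalent phenols with loss of water, returning to the route at 12.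

Step 2. The silyl group may be lost by hydrolysis during isolation, or a hexadecanoyl group may migrate to the carboxylate under the basic conditions, so that the material no longer acylates the ylide cleanly. The fallback activates the acid as its chloride and uses the unsilylated ylide. It sets out from 3, which with oxalyl chloride and catalytic DMF in CH2Cl2 should give 2,6-bis(hexadecanoyloxy)benzoyl chloride F3. Slow addition of 7 (2 equiv, made from 5 and NaN(SiMe3)2 as in step 3) to F3 in THF at −78 °C should give C-acylation, the second equivalent of 7 removing the acidic proton of the acylphosphonium salt. The precipitated methyltriphenylphosphonium chloride is filtered off, and the fallback returns to the route at 10, which is heated as in step 4 to give 11.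

Step 1. The two phenols are hydrogen-bonded to the carboxyl group and may esterify incompletely, acid chloride may be diverted into mixed anhydrides that survive the quench, and the electron-rich acid may decarboxylate if the mixture warms. The fallback masks the carboxyl group first. It sets out from 1, which with benzyl bromide and KHCO3 in DMF should alkylate only at the carboxylate to give benzyl 2,6-dihydroxybenzoate F4. Acylation with 2, Et3N and catalytic DMAP in CH2Cl2 should give benzyl 2,6-bis(hexadecanoyloxy)benzoate F5. Hydrogenolysis over Pd/C under H2 in ethyl acetate should cleave only the benzyl ester, returning to the route at 3.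

Further compounds
F1 | step 4 | 2',6'-dihydroxyacetophenone (purchased) | CC(=O)c1c(O)cccc1O
F2 | step 4 | 1-(2,6-dihydroxyphenyl)octadecane-1,3-dione | CCCCCCCCCCCCCCCC(=O)CC(=O)c1c(O)cccc1O
F3 | step 2 | 2,6-bis(hexadecanoyloxy)benzoyl chloride | CCCCCCCCCCCCCCCC(=O)Oc1cccc(OC(=O)CCCCCCCCCCCCCCC)c1C(=O)Cl
F4 | step 1 | benzyl 2,6-dihydroxybenzoate | O=C(OCc1ccccc1)c1c(O)cccc1O
F5 | step 1 | benzyl 2,6-bis(hexadecanoyloxy)benzoate | CCCCCCCCCCCCCCCC(=O)Oc1cccc(OC(=O)CCCCCCCCCCCCCCC)c1C(=O)OCc1ccccc1
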